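Substrate cannot react by substrate + partner → target + by-product without meeting a partner, one for one. Meanwhile partner → decomposed reagent takes partner away, and target ⇌ isomer of the product shares out what is formed.

all flasks: substrate 0.50 M

| charge | partner | remark | time |
|---|---|---|---|
| south-west | 0.25 M | the very flask that is asked about, followed so far |  |
| east | 0.12 M | run made earlier |  |
| flask | 0.250 M |  | 5.0 h |

south-west run (percent of the substrate charged)

| time / min | substrate / % | target / % |
|---|---|---|
| 8.00 | 52.5 | 45.2 |
| 12.0 | 52.5 | 44.1 |
| 20.0 | 51.9 | 41.8 |
| 30.0 | 52.9 | 40.6 |
| 50.0 | 52.6 | 36.9 |
| 90.0 | 52.4 | 34.1 |

east run (percent of the substrate charged)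

| time / h | substrate / % | target / % |
|---|---|---|
| 0.833 | 77.1 | 17.6 |
| 1.50 | 77.1 | 16.8 |
| 2.50 | 77.6 | 15.2 |
| 3.00 | 76.8 | 15.5 |
| 4.00 | 76.3 | 15.1 |
| 5.00 | 77.3 | 16.0 |

(standard deviation of a reading: 0.3 percentage points)

- the earlier runs were read with a standard deviation of 0.3 percentage points
- steps under discussion: substrate + partner -> target + by-product; target <-> isomer of the product; partner -> decomposed reagent
- the reaction counts as stopped when no species that holds the substrate changes by six tenths of a point or more over the second half of the time

- the state of affairs at 5.0 h: stopped, and by what, or still going (it is still moving / all of the substrate has reacted / the partner has run out first / forward and back rates have come level)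
- share of the substrate used up at 5.0 h
- target at 5.0 h, in percent of the substrate charged
- isomer of the product at 5.0 h, in percent of the substrate charged

Turned round, the question reads: for this flask to use up its substrate, the partner would have to deliver as much as the substrate charged. The substrate readings stand flat, with mean S = 52.5% in the south-west run and 77.0% in the east run. Whether these plateaus belong to the partner shows in powers of ten:

log10 (partner charge, south-west over east) = 0.319
log10 (substrate consumed, south-west over east) = 0.315

Between these two runs, at the same substrate charge, conversion thus moves with the partner charge, power for power. With c_A and c_B the starting concentrations of substrate and partner, the south-west readings give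

φ = (1 − S) c_A / c_B = 0.951

This φ, the partner yield, is the substrate consumed per partner charged. In the flask asked about, the partner is reckoned to deliver 0.238 M, less than the 0.50 M of substrate. My reckoning therefore stops it at a conversion of φ c_B / c_A = 47.5%, which is 0.322 in log10 short of complete use.

The forecast says the partner has run out first, with conversion 47.5%, target 31.9% and isomer of the product 15.6%, on the ground that “the plateau scales with the partner charged”.

In the flask, the partner has run out first, with conversion 47.5%, target 31.8% and isomer of the product 15.7%.

    substrate + partner → target + by-product (k = 0.0614 M⁻¹ s⁻¹)
    target ⇌ isomer of the product (K = 0.493, k = 1.25 × 10⁻⁴ s⁻¹)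
    partner → decomposed reagent (k = 0.00119 s⁻¹)

At 5.00 h the flask holds 0% of its partner, the limiting reagent. The same run without the shrinking partner supply reaches 100% conversion instead of 47.5%, so that supply is what stops the substrate. Carried to a neighbouring flask, with 0.10 M of partner and the same substrate, φ gives 19.0%, and that neighbour reaches 19.2%.

The numbers in the tables stem from a simulated flask for substances that don't exist; noise was put on by code.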